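## Structural features

The target is a 2-arylbenzofuran. The benzofuran (O1, C2, C3, C3a, C4–C7, C7a) carries free hydroxyls at C4 and C6, hydrogen at C3 and C5, and at C7 a 3-methylbut-3-en-2-yl group whose benzylic carbon is the only stereocentre; the SMILES reads as (R) (aryl > isopropenyl > methyl > H). C2 is bonded to C5 of a 2,2-dimethylchroman whose benzene ring is pentasubstituted: ring CH2 at C4a, the benzofuran at C5, a prenyl group at C6, a hydroxyl at C7 and the ring oxygen at C8a, leaving only C8–H. The stereocentre has no neighbouring stereocentre to relay from, so a reagent must set it. It is both benzylic and allylic, so migration of the isopropenyl double bond into conjugation would erase it. The fragile parts are the three electron-rich phenols, the two alkenes that each sit ortho to a phenolic oxygen (acid would close a second chroman or a dihydrobenzofuran) and the enol-ether-like C2=C3 bond; acid, hydrogenation and strong oxidants are therefore excluded late, and protection must be fluoride-labile. The real difficulties are the aryl–heteroaryl bond at a carbon flanked on both sides (chroman C5), the distinction of like positions on two oxygen-rich rings (C6 against C8 on the chroman; C5 against C7 and O4 against O6 on the benzofuran), and a defined stereocentre at the most crowded benzofuran carbon. The key step uses the benzo ring C3a–C4–C5–C6–C7–C7a: oxygen on C4 and C6 with hydrogen on C5 (and, at that stage, C7) is what results when a ketene carbonyl carbon (C4), the two carbons of a siloxyalkyne (C5, C6) and a former diazo carbon (C7) are joined onto the C7a–C3a edge, which is the C2–C3 bond of a 2-arylfuran, and it delivers O4 as a free phenol and O6 as a silyl ether.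

## Logic of the disconnections

**44 from 43.** The three O–Si bonds are cut last. All phenols stay masked by one kind of silyl group until every organometallic and iodine-mediated step is over. The forward step must be a buffered fluoride treatment that leaves both alkenes and the stereocentre alone.

**43 from 38 and 39.** The bond between the stereocentre and the isopropenyl carbon is cut. This puts boron on the stereocentre, from which a 1,2-shift to an alkenyl carbon proceeds with retention, and it brings the 1,1-disubstituted alkene in at the end, when nothing remains that could move it into conjugation. The forward step must let iodine react with the alkenyl boronate faster than with the prenyl group or the arenes.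

**38 from 34 and 35.** The C7–CH bond is cut. The stereocentre then comes from an achiral aryl boronate and a two-carbon carbenoid whose configuration is fixed by a chiral diamine; the aryl group shifts from boron to carbon with inversion. Working back from (R) in 44 through the retentive step and the invertive shift, 36 must be (R), which requires the (+) antipode of the diamine; the more common (−) antipode would lead to the enantiomer of 44. The demand is boronate formation at a boron atom next to a bulky silyl ether.

**34 from 32, 32 from 31, 31 from 30.** The C7–B bond is traced to a C7–I bond, the O4–Si bond is cut, then the C7–I bond. In 30, C7 is para to the only free hydroxyl, so the substrate itself directs halogenation there. The forward step must prefer C7 over C5, C3, chroman C8 and the prenyl alkene.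

**30 from 21 and 25 (the strategic cut).** Four bonds of the benzo ring are cut: C3a–C4, C4–C5, C6–C7 and C7–C7a (forward, the last arises by shift of the furyl carbon from C4 to C7). A hexasubstituted benzene ring is exchanged for a 2,5-disubstituted furan and a two-carbon ynol ether, and the O4/O6 distinction comes for free. The demand is that the ketene from 21 meets 25 before it dimerises or acylates the product, with the orientation set by polarity.

**21 from 19; 19 from 12 and 15; 15 from 13 and 14.** The C=N2 bond is cut back to a methyl ketone, then the bond between furan C5 and chroman C5, then the ketal. A small furyl nucleophile is the least demanding partner for the crowded carbon of 12, and the masked acetyl group in 15 means no strong base meets the prenyl-bearing intermediate. The catalyst must insert into a di-ortho-substituted C–O bond.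

**12 from 11, 11 from 9, 9 from 7 and 8.** The O–S bond is cut, the C6–CH2 bond is cut by a retro-(3,3) shift to the O5 ether, then the O5–C bond. C6 is the only free carbon ortho to O5, so the shift cannot place the prenyl group at C8, which an electrophilic halogenation could not guarantee; the same oxygen then becomes the leaving group. The demand is ether formation at the tertiary allyl terminus.

**7 from 4, 4 from 3, 3 from 1 and 2.** The C4 methylene is traced to a ketone, the O7–Si bond is cut, and the pyranone ring is opened at C4–C4a and O1–C2. The ketone distinguishes O5 (hydrogen-bonded) from O7, and the O5–H beside it allows its mild removal before any alkene is present. What remains is symmetric 1 and the four-carbon acid 2.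

**25 from 22.** The O–Si bond is cut; the ynolate 24 arises by cycloreversion of 23. The demand is silylation at oxygen and not at carbon.

## Other disconnections considered

**Alternative 1:** The furan C2=C3 bond is cut and O1–C2 is traced to an aryl ester. The precursor is phosphonium salt A2, in which the phenol oxygen next to the CH2P group is acylated by the chroman acid and the ring already carries the (R) side chain. Forward, triethylamine forms the ylide, which attacks the neighbouring ester carbonyl; loss of Ph3PO gives A1, one fluoride step from 44.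
- In favour: this closure is a dependable, purely thermal route to 2-arylbenzofurans, and nothing has to be done on the finished benzofuran.
- Against: A2 needs a hexasubstituted phloroglucinol ring with the side chain, a benzylic carbon and three differentiated oxygens. Its ester joins a phenol flanked by two carbon substituents to a 2,6-disubstituted aroyl group, so both the acylation and the ylide attack on that shielded carbonyl are sterically disfavoured. The stereocentre would still have to come from the same boron chemistry, now on a ring that must afterwards be functionalised beside it.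
- Comparison: on structure it is the equal of the chosen plan in convergence and better in leaving only deprotection at the end. On mechanism it is better in simplicity (no light, no diazo compound). On step economy it is expected to be worse, since the phenol half of A2 alone needs about as many steps as the chosen route spends on the whole benzofuran, while the chosen plan builds the ring and distinguishes O4 from O6 in one step.

**Alternative 2:** The chroman benzene ring is cut at C5–C6 and C4a–C8a. Forward, diene A4 adds to ynone A5 in a (4+2) cycloaddition; loss of methanol and of the trimethylsilyl groups gives the 2,4-dihydroxyaryl ketone A3.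
- In favour: polarity fixes the orientation; prenyl, both oxygens, the benzofuranyl group and an acyl handle for the pyran ring arrive in one step; no cross-coupling at a hindered carbon is needed. As a de novo arene construction it is the equal of the chosen key step in concept.
- Against: A5 has two electrophilic sites (ynone and cross-conjugated enone), and the substituted terminus of A4 is slow, so the (3+3) mode to a salicylate can compete. A3 has two free resorcinol hydroxyls to tell apart. After oxa-Michael closure the C4 ketone must be removed with prenyl and furan present and without an ortho hydroxyl, for which no mild method is available. The benzofuran of A3 still lacks the C7 side chain, so the whole late sequence remains.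
- Comparison: on structure it builds the easier ring (the chosen route reaches 12 from 1 in six steps) and leaves the harder one. On mechanism it is better in operational simplicity. On step economy it is worse: A5 needs its own synthesis, at least four steps follow A3 before the chroman is complete, and the six late steps are unchanged.

**Alternative 3:** The furan is cut at C3–C3a and O1–C2. The precursor is the O-aryl oxime A7, from methyl ketone A8 (one coupling step from 12) and the O-arylhydroxylamine A9 of a symmetric phloroglucinol bis-silyl ether. Forward, N-trifluoroacetylation (TFAA, DMAP) gives an ene-hydroxylamine that undergoes a (3,3) shift with N–O cleavage; the freed phenol adds to the imine carbon and trifluoroacetamide is lost, giving A6.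
- In favour: the aryl unit is symmetric, so the shift has no regiochemical choice, which makes it the equal of the chosen plan in regiocontrol. The ring atoms come from cheap 1 and are not built. No light, diazo compound or special alkyne is needed.
- Against: condensation at the doubly ortho-substituted ketone A8 is slow, and the electron-rich N–O compound A9 is fragile. The acylating medium generates trifluoroacetic acid next to the prenyl group and silyl ethers. A6 has two identical silyl ethers, so later substitution at C7 cannot use a free para hydroxyl and relies on sterics alone. The six late steps are unchanged.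
- Comparison: on mechanism (a thermal sigmatropic cascade) and on step economy (about two steps shorter to the benzofuran) it is the better of the two. The chosen plan is kept because it avoids the hindered condensation and the N–O reagent and delivers O4 and O6 already distinguished.

Key step: step 11

## Remarks before the steps

- Notation: Chm = 2,2-dimethyl-6-(3-methylbut-2-enyl)-7-(triisopropylsilyloxy)chroman-5-yl.
- Assumption: 8, 22, 35 and (+)-sparteine are taken as purchasable; 8 and 35 are otherwise each one acylation step from a bulk alcohol.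
- Remark on the chemistry: the connectivities of the diazo ketone and of the benzannulation product stand as checked atom by atom against the mechanism. The chroman oxygen carries TIPS (not TBS) in 21 and 30, because that ether must survive aqueous borohydride, organolithiums and methoxide, and one silyl type allows a single final deprotection.
- Remark on stereochemistry: the target is (R), which requires (+)-sparteine in step 15.

## Route

Step 1
Reactants: 1 phloroglucinol; 2 3-methylbut-2-enoic acid
Product: 3 5,7-dihydroxy-2,2-dimethylchroman-4-one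
Conditions: P2O5, MeSO3H, 70 °C
Reagents that add atoms: none
Why: Friedel–Crafts acylation of 1 by the activated acid and tandem oxa-Michael addition close the 2,2-dimethylchromanone in one operation; the symmetry of 1 removes any question of site and the product is deactivated toward a second acylation.

Step 2
Reactants: 3 5,7-dihydroxy-2,2-dimethylchroman-4-one
Product: 4 5-hydroxy-2,2-dimethyl-7-(triisopropylsilyloxy)chroman-4-one
Conditions: TIPSCl (1.05 equiv), imidazole, DMF, 0 °C
Reagents that add atoms: triisopropylsilyl chloride, CC(C)[Si](Cl)(C(C)C)C(C)C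
Why: Selective O-silylation: the C5 hydroxyl is locked in a hydrogen bond to the C4 carbonyl and is far less nucleophilic, so one equivalent of silyl chloride should go to O7.

Step 3
Reactants: 4 5-hydroxy-2,2-dimethyl-7-(triisopropylsilyloxy)chroman-4-one
Product: 7 2,2-dimethyl-7-(triisopropylsilyloxy)chroman-5-ol, via aryl ethyl carbonate 5 (not isolated), via ortho-quinone methide 6 (not isolated)
Conditions: ClCO2Et, Et3N, THF, 0 °C; then NaBH4, H2O, 0 °C to rt
Reagents that add atoms: none
Why: Carbonate-mediated borohydride deoxygenation of an ortho-acylphenol: hydride addition to the ketone of 5 is followed by loss of ethyl carbonate to give 6, which a second hydride reduces at C4. The method needs exactly the free O5–H beside the carbonyl and is run before any alkene is present.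

Step 4
Reactants: 7 2,2-dimethyl-7-(triisopropylsilyloxy)chroman-5-ol; 8 tert-butyl 2-methylbut-3-en-2-yl carbonate
Product: 9 2,2-dimethyl-5-(2-methylbut-3-en-2-yloxy)-7-(triisopropylsilyloxy)chroman
Conditions: Pd(PPh3)4 (3 mol %), THF, 0 °C
Reagents that add atoms: none
Why: Palladium-catalysed allylic etherification (Tsuji–Trost type): zerovalent palladium ionises 8 to a 1,1-dimethylallyl complex and tert-butoxide, and the phenoxide attacks the more substituted terminus under kinetic control at low temperature to give the branched ether.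

Step 5
Reactants: 9 2,2-dimethyl-5-(2-methylbut-3-en-2-yloxy)-7-(triisopropylsilyloxy)chroman
Product: 11 2,2-dimethyl-6-(3-methylbut-2-enyl)-7-(triisopropylsilyloxy)chroman-5-ol, via cyclohexadienone 10 (not isolated)
Conditions: PhNEt2, 130 °C
Reagents that add atoms: none
Why: Aromatic Claisen rearrangement: the (3,3) shift can only deliver the allyl terminus to C6, the one free position ortho to O5, and inversion of the allyl unit turns the 1,1-dimethylallyl ether into a linear prenyl group. Enolisation of 10 restores the phenol, and the amine solvent keeps the medium non-acidic so the ortho-prenylphenol does not cyclise.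

Step 6
Reactants: 11 2,2-dimethyl-6-(3-methylbut-2-enyl)-7-(triisopropylsilyloxy)chroman-5-ol
Product: 12 2,2-dimethyl-6-(3-methylbut-2-enyl)-7-(triisopropylsilyloxy)chroman-5-yl trifluoromethanesulfonate
Conditions: Tf2O, pyridine, CH2Cl2, −78 to 0 °C
Reagents that add atoms: trifluoromethanesulfonic anhydride, O=S(=O)(OS(=O)(=O)C(F)(F)F)C(F)(F)F
Why: O-Sulfonylation of the hindered phenol with the most reactive triflating agent; pyridine scavenges triflic acid so that the prenyl group and the silyl ether see no free acid.

Step 7
Reactants: 13 2-acetylfuran; 14 ethane-1,2-diol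
Product: 15 2-(furan-2-yl)-2-methyl-1,3-dioxolane
Conditions: p-TsOH (cat.), benzene, reflux, Dean–Stark
Reagents that add atoms: none
Why: Acid-catalysed ketalisation with azeotropic removal of water; the acetyl group is masked so that the furan can be lithiated at C5 in the next step.

Step 8
Reactants: 12 2,2-dimethyl-6-(3-methylbut-2-enyl)-7-(triisopropylsilyloxy)chroman-5-yl trifluoromethanesulfonate; 15 2-(furan-2-yl)-2-methyl-1,3-dioxolane
Product: 19 1-(5-Chm-furan-2-yl)ethanone, via 5-lithiofuran ketal 16 (not isolated), via furylzinc chloride 17 (not isolated), via biaryl ketal 18 (not isolated)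
Conditions: 15, n-BuLi, THF, −78 to 0 °C; ZnCl2, 0 °C to rt; 12, Pd2(dba)3 (2.5 mol %), XPhos (10 mol %), 65 °C; then 1 M HCl, THF, rt
Reagents that add atoms: water, O
Why: Furan α-lithiation, transmetalation to zinc and Negishi coupling: the bulky electron-rich biarylphosphine lets zerovalent palladium insert into the di-ortho-substituted aryl triflate, and the small 2-furylzinc partner keeps transmetalation and reductive elimination feasible. Dilute acid in the work-up hydrolyses the furan-activated dioxolane without affecting the TIPS ether or the prenyl group.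

Step 9
Reactants: 19 1-(5-Chm-furan-2-yl)ethanone
Product: 21 2-diazo-1-(5-Chm-furan-2-yl)ethanone, via trifluoroacetyl diketone 20 (not isolated)
Conditions: LiN(SiMe3)2, THF, −78 °C; CF3CO2CH2CF3, −78 °C; then 4-AcNHC6H4SO2N3, Et3N, H2O, MeCN, rt
Reagents that add atoms: 4-acetamidobenzenesulfonyl azide, CC(=O)Nc1ccc(cc1)S(=O)(=O)N=[N+]=[N-]
Why: Detrifluoroacetylative diazo transfer: the kinetic lithium enolate of the methyl ketone is acylated to 20, whose activated methylene accepts the diazo group from the sulfonyl azide, and cleavage of the trifluoroacetyl group leaves the diazomethyl ketone. The activation is needed because a simple methyl ketone does not undergo direct diazo transfer.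

Step 10
Reactants: 22 3-phenylisoxazole
Product: 25 triisopropylsiloxyethyne, via 5-lithio-3-phenylisoxazole 23 (not isolated), via lithium ethynolate 24 (not isolated)
Conditions: n-BuLi, THF, −78 to −20 °C; TIPSOTf, −78 to 0 °C
Reagents that add atoms: triisopropylsilyl trifluoromethanesulfonate, CC(C)[Si](OS(=O)(=O)C(F)(F)F)(C(C)C)C(C)C
Why: Deprotonation at C5 of the isoxazole triggers cycloreversion of 23 to benzonitrile and 24; the hard, bulky silyl triflate should silylate the ambident ynolate on oxygen, as is general for triisopropylsilyl ynol ethers. The product is acid-labile and is used soon after filtration through basic alumina.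

Step 11
Reactants: 21 2-diazo-1-(5-Chm-furan-2-yl)ethanone; 25 triisopropylsiloxyethyne
Product: 30 2-[2,2-dimethyl-6-(3-methylbut-2-enyl)-7-(triisopropylsilyloxy)chroman-5-yl]-6-(triisopropylsilyloxy)benzofuran-4-ol, via furylketene 26 (not isolated), via 4-furylcyclobutenone 27 (not isolated), via dienylketene 28 (not isolated), via 3aH-benzofuran-4-one 29 (not isolated)
Conditions: 25 (2.5 equiv), ClCH2CH2Cl, hν (300 nm), rt; then 80 °C
Reagents that add atoms: none
Why: Light expels N2 from 21 and the furyl group shifts from the carbonyl carbon to the former diazo carbon (Wolff rearrangement, new bond C7–C7a) to give 26. The electrophilic ketene carbonyl carbon bonds to the unsubstituted, nucleophilic alkyne carbon of 25 and the ketene α-carbon to the siloxy-bearing carbon in a (2+2) cycloaddition (C4–C5 and C6–C7), giving 27. Reversible 4π electrocyclic opening of 27 gives 28, and the isomer with the furan cis to the ketene closes by thermal disrotatory 6π electrocyclisation onto furan C3 (C3a–C4), which is the mode by which the six-membered benzo ring forms; 29 then enolises to the phenol. The closest known reaction type is the second-generation Danheiser benzannulation of aryl and heteroaryl diazomethyl ketones with siloxyalkynes. No stereocentre is created, since the sp3 carbons of 27 and 29 are transient and the product ring is aromatic. The step needs regiocontrol in the (2+2) event, secured by ketene/ynol ether polarity; a single site of closure, secured because only C3 of the 2,5-disubstituted furan is adjacent to the ketene-bearing carbon; and chemoselectivity over the prenyl alkene, secured by the much higher ketenophilicity of the siloxyalkyne used in excess. The product carries O4 as a free hydroxyl, O6 as a silyl ether and hydrogen at C7, which the next steps use.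

Step 12
Reactants: 30 2-Chm-6-(triisopropylsilyloxy)benzofuran-4-ol
Product: 31 2-Chm-7-iodo-6-(triisopropylsilyloxy)benzofuran-4-ol
Conditions: NIS (1.0 equiv), CH2Cl2, −40 to 0 °C, dark
Reagents that add atoms: N-iodosuccinimide, O=C1CCC(=O)N1I
Why: Electrophilic aromatic iodination of a phenol: C7 is para to the only free hydroxyl and ortho to two further oxygens, whereas C5 is squeezed between OH and OTIPS and C3 lies between the twisted aryl group and O4. The free phenol should react at low temperature, far faster than the prenyl alkene or the fully silylated chroman ring.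

Step 13
Reactants: 31 2-Chm-7-iodo-6-(triisopropylsilyloxy)benzofuran-4-ol
Product: 32 2-Chm-7-iodo-4,6-bis(triisopropylsilyloxy)benzofuran
Conditions: TIPSOTf, 2,6-lutidine, CH2Cl2, 0 °C
Reagents that add atoms: triisopropylsilyl trifluoromethanesulfonate, CC(C)[Si](OS(=O)(=O)C(F)(F)F)(C(C)C)C(C)C
Why: Silylation of the remaining phenol removes the acidic proton before the organolithium steps and gives the tris-TIPS pattern that one fluoride treatment clears at the end.

Step 14
Reactants: 32 2-Chm-7-iodo-4,6-bis(triisopropylsilyloxy)benzofuran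
Product: 34 2-Chm-7-(4,4,5,5-tetramethyl-1,3,2-dioxaborolan-2-yl)-4,6-bis(triisopropylsilyloxy)benzofuran, via aryllithium 33 (not isolated)
Conditions: t-BuLi (2.1 equiv), Et2O, −78 °C; i-PrOBpin, −78 °C to rt
Reagents that add atoms: 2-isopropoxy-4,4,5,5-tetramethyl-1,3,2-dioxaborolane, CC(C)OB1OC(C)(C)C(C)(C)O1
Why: Iodine–lithium exchange at −78 °C is faster than any deprotonation, and 33 is trapped at once by the isopropoxyborolane. The bulk of the TIPS group and the low temperature suppress 1,3 O-to-C silyl migration in the ortho-lithio silyl ether.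

Step 15
Reactants: 34 2-Chm-7-(4,4,5,5-tetramethyl-1,3,2-dioxaborolan-2-yl)-4,6-bis(triisopropylsilyloxy)benzofuran; 35 ethyl N,N-diisopropylcarbamate
Product: 38 2-Chm-7-[(1S)-1-(4,4,5,5-tetramethyl-1,3,2-dioxaborolan-2-yl)ethyl]-4,6-bis(triisopropylsilyloxy)benzofuran, via lithiated carbamate 36 (not isolated), via boronate complex 37 (not isolated)
Conditions: 35, s-BuLi, (+)-sparteine, Et2O, −78 °C; 34, −78 °C; MgBr2·OEt2, −78 °C to reflux
Reagents that add atoms: none
Why: Sparteine-mediated asymmetric deprotonation and lithiation–borylation: s-BuLi with (+)-sparteine removes the pro-R hydrogen of 35 to give the configurationally stable (R) carbenoid 36, boron adds with retention to give 37, and the aryl group migrates from boron to carbon antiperiplanar to the carbamate with inversion, which sets the stereocentre as (S) in 38. (+)-Sparteine is required, because the (−) antipode would end in the enantiomer of the target.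

Step 16
Reactants: 38 2-Chm-7-[(1S)-1-(4,4,5,5-tetramethyl-1,3,2-dioxaborolan-2-yl)ethyl]-4,6-bis(triisopropylsilyloxy)benzofuran; 39 2-bromopropene
Product: 43 2-Chm-7-[(2R)-3-methylbut-3-en-2-yl]-4,6-bis(triisopropylsilyloxy)benzofuran, via isopropenyllithium 40 (not isolated), via alkenylboronate complex 41 (not isolated), via iodoalkyl boronic ester 42 (not isolated)
Conditions: 39, t-BuLi, THF, −78 °C; 38, −78 to 0 °C; I2, MeOH, −78 °C; NaOMe, MeOH, −78 °C to rt
Reagents that add atoms: none
Why: Zweifel olefination: 40 adds to boron to give 41, iodine forms an iodonium ion that triggers 1,2-shift of the benzylic carbon with retention to give 42, and methoxide induces anti elimination of boron and iodide to release the 1,1-disubstituted alkene. The spatial arrangement at the stereocentre is unchanged; the descriptor becomes (R) only because isopropenyl outranks methyl whereas boron ranked below it.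

Step 17
Reactants: 43 2-Chm-7-[(2R)-3-methylbut-3-en-2-yl]-4,6-bis(triisopropylsilyloxy)benzofuran
Product: 44 2-[7-hydroxy-2,2-dimethyl-6-(3-methylbut-2-enyl)chroman-5-yl]-7-[(2R)-3-methylbut-3-en-2-yl]benzofuran-4,6-diol
Conditions: Bu4NF, AcOH, THF, 0 °C to rt
Reagents that add atoms: none
Why: Fluoride cleaves the three aryl silyl ethers; acetic acid buffers the phenoxides so that neither the benzylic-allylic stereocentre nor the alkenes ortho to the freed phenols meet strong base or acid.

## Compound list

Chm = 2,2-dimethyl-6-(3-methylbut-2-enyl)-7-(triisopropylsilyloxy)chroman-5-yl.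

1 | phloroglucinol | Oc1cc(O)cc(O)c1 | starting material
2 | 3-methylbut-2-enoic acid | CC(C)=CC(=O)O | starting material
3 | 5,7-dihydroxy-2,2-dimethylchroman-4-one | CC1(C)CC(=O)c2c(O)cc(O)cc2O1 | intermediate
4 | 5-hydroxy-2,2-dimethyl-7-(triisopropylsilyloxy)chroman-4-one | CC1(C)CC(=O)c2c(O)cc(O[Si](C(C)C)(C(C)C)C(C)C)cc2O1 | intermediate
5 | ethyl 2,2-dimethyl-4-oxo-7-(triisopropylsilyloxy)chroman-5-yl carbonate (not isolated) | CCOC(=O)Oc1cc(O[Si](C(C)C)(C(C)C)C(C)C)cc2OC(C)(C)CC(=O)c12 | intermediate
6 | 2,2-dimethyl-7-(triisopropylsilyloxy)-2,3-dihydrochromen-5-one, the ortho-quinone methide (not isolated) | O=C1C=C(O[Si](C(C)C)(C(C)C)C(C)C)C=C2OC(C)(C)CC=C12 | intermediate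
7 | 2,2-dimethyl-7-(triisopropylsilyloxy)chroman-5-ol | CC1(C)CCc2c(O)cc(O[Si](C(C)C)(C(C)C)C(C)C)cc2O1 | intermediate
8 | tert-butyl 2-methylbut-3-en-2-yl carbonate | C=CC(C)(C)OC(=O)OC(C)(C)C | starting material
9 | 2,2-dimethyl-5-(2-methylbut-3-en-2-yloxy)-7-(triisopropylsilyloxy)chroman | C=CC(C)(C)Oc1cc(O[Si](C(C)C)(C(C)C)C(C)C)cc2OC(C)(C)CCc12 | intermediate
10 | 2,2-dimethyl-6-(3-methylbut-2-enyl)-7-(triisopropylsilyloxy)-3,4-dihydro-6H-chromen-5-one, racemic at C6 (not isolated) | CC(C)=CCC1C(=O)C2=C(C=C1O[Si](C(C)C)(C(C)C)C(C)C)OC(C)(C)CC2 | intermediate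
11 | 2,2-dimethyl-6-(3-methylbut-2-enyl)-7-(triisopropylsilyloxy)chroman-5-ol | CC(C)=CCc1c(O)c2CCC(C)(C)Oc2cc1O[Si](C(C)C)(C(C)C)C(C)C | intermediate
12 | 2,2-dimethyl-6-(3-methylbut-2-enyl)-7-(triisopropylsilyloxy)chroman-5-yl trifluoromethanesulfonate | CC(C)=CCc1c(OS(=O)(=O)C(F)(F)F)c2CCC(C)(C)Oc2cc1O[Si](C(C)C)(C(C)C)C(C)C | intermediate
13 | 2-acetylfuran | CC(=O)c1ccco1 | starting material
14 | ethane-1,2-diol | OCCO | starting material
15 | 2-(furan-2-yl)-2-methyl-1,3-dioxolane | CC1(c2ccco2)OCCO1 | intermediate
16 | 2-(5-lithiofuran-2-yl)-2-methyl-1,3-dioxolane (not isolated) | CC1(c2ccc([Li])o2)OCCO1 | intermediate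
17 | [5-(2-methyl-1,3-dioxolan-2-yl)furan-2-yl]zinc chloride (not isolated) | CC1(c2ccc([Zn]Cl)o2)OCCO1 | intermediate
18 | 2-(5-Chm-furan-2-yl)-2-methyl-1,3-dioxolane (not isolated) | CC1(c2ccc(-c3c(CC=C(C)C)c(O[Si](C(C)C)(C(C)C)C(C)C)cc4OC(C)(C)CCc34)o2)OCCO1 | intermediate
19 | 1-(5-Chm-furan-2-yl)ethanone | CC(=O)c1ccc(-c2c(CC=C(C)C)c(O[Si](C(C)C)(C(C)C)C(C)C)cc3OC(C)(C)CCc23)o1 | intermediate
20 | 4,4,4-trifluoro-1-(5-Chm-furan-2-yl)butane-1,3-dione (not isolated) | O=C(CC(=O)C(F)(F)F)c1ccc(-c2c(CC=C(C)C)c(O[Si](C(C)C)(C(C)C)C(C)C)cc3OC(C)(C)CCc23)o1 | intermediate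
21 | 2-diazo-1-{5-[2,2-dimethyl-6-(3-methylbut-2-enyl)-7-(triisopropylsilyloxy)chroman-5-yl]furan-2-yl}ethanone | [N-]=[N+]=CC(=O)c1ccc(-c2c(CC=C(C)C)c(O[Si](C(C)C)(C(C)C)C(C)C)cc3OC(C)(C)CCc23)o1 | intermediate
22 | 3-phenylisoxazole | c1ccc(-c2ccon2)cc1 | starting material
23 | 5-lithio-3-phenylisoxazole (not isolated) | [Li]c1cc(-c2ccccc2)no1 | intermediate
24 | lithium ethynolate (not isolated) | [Li+].[O-]C#C | intermediate
25 | triisopropylsiloxyethyne | C#CO[Si](C(C)C)(C(C)C)C(C)C | intermediate
26 | 2-(5-Chm-furan-2-yl)ethenone, the furylketene (not isolated) | O=C=Cc1ccc(-c2c(CC=C(C)C)c(O[Si](C(C)C)(C(C)C)C(C)C)cc3OC(C)(C)CCc23)o1 | intermediate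
27 | 4-(5-Chm-furan-2-yl)-3-(triisopropylsilyloxy)cyclobut-2-en-1-one, racemic at C4 (not isolated) | O=C1C=C(O[Si](C(C)C)(C(C)C)C(C)C)C1c1ccc(-c2c(CC=C(C)C)c(O[Si](C(C)C)(C(C)C)C(C)C)cc3OC(C)(C)CCc23)o1 | intermediate
28 | 4-(5-Chm-furan-2-yl)-3-(triisopropylsilyloxy)buta-1,3-dien-1-one, furan cis to C2 (not isolated) | O=C=C/C(O[Si](C(C)C)(C(C)C)C(C)C)=C\c1ccc(-c2c(CC=C(C)C)c(O[Si](C(C)C)(C(C)C)C(C)C)cc3OC(C)(C)CCc23)o1 | intermediate
29 | 2-Chm-6-(triisopropylsilyloxy)-3aH-benzofuran-4-one, racemic at C3a (not isolated) | O=C1C=C(O[Si](C(C)C)(C(C)C)C(C)C)C=C2OC(c3c(CC=C(C)C)c(O[Si](C(C)C)(C(C)C)C(C)C)cc4OC(C)(C)CCc34)=CC12 | intermediate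
30 | 2-[2,2-dimethyl-6-(3-methylbut-2-enyl)-7-(triisopropylsilyloxy)chroman-5-yl]-6-(triisopropylsilyloxy)benzofuran-4-ol | CC(C)[Si](C(C)C)(C(C)C)Oc1cc(O)c2cc(-c3c(CC=C(C)C)c(O[Si](C(C)C)(C(C)C)C(C)C)cc4OC(C)(C)CCc34)oc2c1 | intermediate
31 | 2-Chm-7-iodo-6-(triisopropylsilyloxy)benzofuran-4-ol | Oc1cc(O[Si](C(C)C)(C(C)C)C(C)C)c(I)c2oc(-c3c(CC=C(C)C)c(O[Si](C(C)C)(C(C)C)C(C)C)cc4OC(C)(C)CCc34)cc12 | intermediate
32 | 2-Chm-7-iodo-4,6-bis(triisopropylsilyloxy)benzofuran | CC(C)[Si](C(C)C)(C(C)C)Oc1cc(O[Si](C(C)C)(C(C)C)C(C)C)c(I)c2oc(-c3c(CC=C(C)C)c(O[Si](C(C)C)(C(C)C)C(C)C)cc4OC(C)(C)CCc34)cc12 | intermediate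
33 | 2-Chm-7-lithio-4,6-bis(triisopropylsilyloxy)benzofuran (not isolated) | CC(C)[Si](C(C)C)(C(C)C)Oc1cc(O[Si](C(C)C)(C(C)C)C(C)C)c([Li])c2oc(-c3c(CC=C(C)C)c(O[Si](C(C)C)(C(C)C)C(C)C)cc4OC(C)(C)CCc34)cc12 | intermediate
34 | 2-Chm-7-(4,4,5,5-tetramethyl-1,3,2-dioxaborolan-2-yl)-4,6-bis(triisopropylsilyloxy)benzofuran | CC(C)[Si](C(C)C)(C(C)C)Oc1cc(O[Si](C(C)C)(C(C)C)C(C)C)c(B3OC(C)(C)C(C)(C)O3)c2oc(-c3c(CC=C(C)C)c(O[Si](C(C)C)(C(C)C)C(C)C)cc4OC(C)(C)CCc34)cc12 | intermediate
35 | ethyl N,N-diisopropylcarbamate | CCOC(=O)N(C(C)C)C(C)C | starting material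
36 | (1R)-1-lithioethyl N,N-diisopropylcarbamate, as its (+)-sparteine complex (not isolated) | C[C@@H]([Li])OC(=O)N(C(C)C)C(C)C | intermediate
37 | lithium boronate complex of 34 with 36, (R) at the carbamate-bearing carbon (not isolated) | C[C@@H]([B-]1(OC(C)(C)C(C)(C)O1)c1c(O[Si](C(C)C)(C(C)C)C(C)C)cc(O[Si](C(C)C)(C(C)C)C(C)C)c2cc(-c3c(CC=C(C)C)c(O[Si](C(C)C)(C(C)C)C(C)C)cc4OC(C)(C)CCc34)oc12)OC(=O)N(C(C)C)C(C)C.[Li+] | intermediate
38 | 2-Chm-7-[(1S)-1-(4,4,5,5-tetramethyl-1,3,2-dioxaborolan-2-yl)ethyl]-4,6-bis(triisopropylsilyloxy)benzofuran | C[C@H](B1OC(C)(C)C(C)(C)O1)c1c(O[Si](C(C)C)(C(C)C)C(C)C)cc(O[Si](C(C)C)(C(C)C)C(C)C)c2cc(-c3c(CC=C(C)C)c(O[Si](C(C)C)(C(C)C)C(C)C)cc4OC(C)(C)CCc34)oc12 | intermediate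
39 | 2-bromopropene | C=C(C)Br | starting material
40 | isopropenyllithium (not isolated) | [Li]C(C)=C | intermediate
41 | lithium isopropenyl boronate complex of 38, benzylic centre as in 38 (not isolated) | C[C@H]([B-]1(C(C)=C)OC(C)(C)C(C)(C)O1)c1c(O[Si](C(C)C)(C(C)C)C(C)C)cc(O[Si](C(C)C)(C(C)C)C(C)C)c2cc(-c3c(CC=C(C)C)c(O[Si](C(C)C)(C(C)C)C(C)C)cc4OC(C)(C)CCc34)oc12.[Li+] | intermediate
42 | 2-Chm-7-[(2R)-4-iodo-3-methyl-3-(4,4,5,5-tetramethyl-1,3,2-dioxaborolan-2-yl)butan-2-yl]-4,6-bis(triisopropylsilyloxy)benzofuran, both epimers at the boron-bearing carbon (not isolated) | C[C@H](C(C)(CI)B1OC(C)(C)C(C)(C)O1)c1c(O[Si](C(C)C)(C(C)C)C(C)C)cc(O[Si](C(C)C)(C(C)C)C(C)C)c2cc(-c3c(CC=C(C)C)c(O[Si](C(C)C)(C(C)C)C(C)C)cc4OC(C)(C)CCc34)oc12 | intermediate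
43 | 2-[2,2-dimethyl-6-(3-methylbut-2-enyl)-7-(triisopropylsilyloxy)chroman-5-yl]-7-[(2R)-3-methylbut-3-en-2-yl]-4,6-bis(triisopropylsilyloxy)benzofuran | C=C(C)[C@@H](C)c1c(O[Si](C(C)C)(C(C)C)C(C)C)cc(O[Si](C(C)C)(C(C)C)C(C)C)c2cc(-c3c(CC=C(C)C)c(O[Si](C(C)C)(C(C)C)C(C)C)cc4OC(C)(C)CCc34)oc12 | intermediate
44 | 2-[7-hydroxy-2,2-dimethyl-6-(3-methylbut-2-enyl)chroman-5-yl]-7-[(2R)-3-methylbut-3-en-2-yl]benzofuran-4,6-diol | C=C(C)[C@@H](C)c1c(O)cc(O)c2cc(-c3c(CC=C(C)C)c(O)cc4c3CCC(C)(C)O4)oc12 | target

## Step count and least certain steps

Total steps: 17. Longest linear sequence: 15 (steps 1–6, 8, 9, 11–17); steps 7 and 10 are side branches.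

**Step 11 (key step).** The benzofuran product absorbs the same light as 21 and may screen the diazo ketone or be degraded by secondary photoreactions. If cycloaddition to the unsubstituted siloxyalkyne is slow, ketene dimerisation or acylation of the newly formed phenol by the ketene can take over. Fallback, from 21 back to 30 without light: silver-catalysed Wolff rearrangement of 21 in aqueous THF (PhCO2Ag, Et3N) should give (5-Chm-furan-2-yl)acetic acid F1. A neutral chlorinating agent (1-chloro-N,N,2-trimethylpropenylamine) should convert it into (5-Chm-furan-2-yl)acetyl chloride F2. Slow addition of Et3N to F2 and excess 25 in toluene generates the same ketene 26 by dehydrochlorination, and heating to 80 °C carries the cyclobutenone through to 30.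

**Step 15.** Formation of the boronate at a boron atom flanked by the TIPS ether may be slow with the sparteine-bound carbenoid. Warming to force it risks loss of configuration or decomposition of 36, and incomplete aryl migration would erode yield and enantiopurity. Fallback, from 32 back to 38: Suzuki–Miyaura vinylation of 32 (vinylboronic acid pinacol ester, Pd(OAc)2, SPhos, K3PO4) should give 2-Chm-7-vinyl-4,6-bis(triisopropylsilyloxy)benzofuran F3. Enantioselective Markovnikov hydroboration of this styrene (CuCl, NaOt-Bu, a chiral bisphosphine such as DTBM-SEGPHOS in the antipode that gives the (S) product, pinacolborane) should then give 38; the unactivated prenyl alkene is not expected to react.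

**Step 10.** The ynolate is ambident and unhindered at carbon, so C-silylation to a silylketene may compete with O-silylation, and the ynolate may be lost by self-condensation during the fragmentation. Fallback, not via an ynolate; it replaces 22, sets out from tetrahydrofuran and returns at 25: cleavage of tetrahydrofuran with n-BuLi and silylation of the resulting enolate with TIPSCl should give triisopropyl(vinyloxy)silane F4. Bromine addition gives (1,2-dibromoethoxy)triisopropylsilane F5, and Et3N eliminates HBr to (Z)-(2-bromovinyloxy)triisopropylsilane F6. LiN(i-Pr)2 (2.2 equiv) then dehydrobrominates F6, and an aqueous quench gives 25.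

**Step 12.** Iodination ortho to the free hydroxyl (C5), double iodination, or attack of the iodonium source on the prenyl alkene would lower selectivity. Fallback, from 30 back to 32 with steric instead of electronic control: silylate first (TIPSOTf, 2,6-lutidine) to 2-Chm-4,6-bis(triisopropylsilyloxy)benzofuran F7, in which C5 is enclosed by two TIPS ethers, then iodinate with NIS in MeCN at 0 °C to reach 32.

**Step 4.** Attack of the phenoxide at the primary terminus, or re-ionisation of the branched ether, would give the linear prenyl ether, which on heating would place a 1,1-dimethylallyl group at C6. Fallback, from 7 back to 11 at the cost of one step: O-allylation (allyl bromide, K2CO3, acetone) to 5-allyloxy-2,2-dimethyl-7-(triisopropylsilyloxy)chroman F8, Claisen rearrangement (PhNEt2, 190 °C) to 6-allyl-2,2-dimethyl-7-(triisopropylsilyloxy)chroman-5-ol F9, then cross-metathesis with 2-methylbut-2-ene (second-generation Grubbs catalyst, CH2Cl2, 40 °C) to 11.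

## Further compounds

F1 | step 11 | (5-Chm-furan-2-yl)acetic acid | OC(=O)Cc1ccc(-c2c(CC=C(C)C)c(O[Si](C(C)C)(C(C)C)C(C)C)cc3OC(C)(C)CCc23)o1
F2 | step 11 | (5-Chm-furan-2-yl)acetyl chloride | ClC(=O)Cc1ccc(-c2c(CC=C(C)C)c(O[Si](C(C)C)(C(C)C)C(C)C)cc3OC(C)(C)CCc23)o1
F3 | step 15 | 2-Chm-7-vinyl-4,6-bis(triisopropylsilyloxy)benzofuran | C=Cc1c(O[Si](C(C)C)(C(C)C)C(C)C)cc(O[Si](C(C)C)(C(C)C)C(C)C)c2cc(-c3c(CC=C(C)C)c(O[Si](C(C)C)(C(C)C)C(C)C)cc4OC(C)(C)CCc34)oc12
F4 | step 10 | triisopropyl(vinyloxy)silane | C=CO[Si](C(C)C)(C(C)C)C(C)C
F5 | step 10 | (1,2-dibromoethoxy)triisopropylsilane | BrCC(Br)O[Si](C(C)C)(C(C)C)C(C)C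
F6 | step 10 | (Z)-(2-bromovinyloxy)triisopropylsilane | Br/C=C\O[Si](C(C)C)(C(C)C)C(C)C
F7 | step 12 | 2-Chm-4,6-bis(triisopropylsilyloxy)benzofuran | CC(C)[Si](C(C)C)(C(C)C)Oc1cc(O[Si](C(C)C)(C(C)C)C(C)C)c2cc(-c3c(CC=C(C)C)c(O[Si](C(C)C)(C(C)C)C(C)C)cc4OC(C)(C)CCc34)oc2c1
F8 | step 4 | 5-allyloxy-2,2-dimethyl-7-(triisopropylsilyloxy)chroman | C=CCOc1cc(O[Si](C(C)C)(C(C)C)C(C)C)cc2OC(C)(C)CCc12
F9 | step 4 | 6-allyl-2,2-dimethyl-7-(triisopropylsilyloxy)chroman-5-ol | C=CCc1c(O)c2CCC(C)(C)Oc2cc1O[Si](C(C)C)(C(C)C)C(C)C
A1 | alternative 1 | 2-[7-(tert-butyldimethylsilyloxy)-2,2-dimethyl-6-(3-methylbut-2-enyl)chroman-5-yl]-4,6-bis(tert-butyldimethylsilyloxy)-7-[(2R)-3-methylbut-3-en-2-yl]benzofuran | C=C(C)[C@@H](C)c1c(O[Si](C)(C)C(C)(C)C)cc(O[Si](C)(C)C(C)(C)C)c2cc(-c3c(CC=C(C)C)c(O[Si](C)(C)C(C)(C)C)cc4c3CCC(C)(C)O4)oc12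
A2 | alternative 1 | {2-[7-(tert-butyldimethylsilyloxy)-2,2-dimethyl-6-(3-methylbut-2-enyl)chroman-5-carbonyloxy]-4,6-bis(tert-butyldimethylsilyloxy)-3-[(2R)-3-methylbut-3-en-2-yl]benzyl}triphenylphosphonium bromide | C=C(C)[C@@H](C)c1c(O[Si](C)(C)C(C)(C)C)cc(O[Si](C)(C)C(C)(C)C)c(C[P+](c2ccccc2)(c2ccccc2)c2ccccc2)c1OC(=O)c1c(CC=C(C)C)c(O[Si](C)(C)C(C)(C)C)cc2OC(C)(C)CCc12.[Br-]
A3 | alternative 2 | 1-{2-[4,6-bis(tert-butyldimethylsilyloxy)benzofuran-2-yl]-4,6-dihydroxy-3-(3-methylbut-2-enyl)phenyl}-3-methylbut-2-en-1-one | CC(C)=CC(=O)c1c(O)cc(O)c(CC=C(C)C)c1-c1cc2c(O[Si](C)(C)C(C)(C)C)cc(O[Si](C)(C)C(C)(C)C)cc2o1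
A4 | alternative 2 | 1-methoxy-7-methyl-1,3-bis(trimethylsilyloxy)octa-1,3,6-triene | COC(O[Si](C)(C)C)=CC(O[Si](C)(C)C)=CCC=C(C)C
A5 | alternative 2 | 1-[4,6-bis(tert-butyldimethylsilyloxy)benzofuran-2-yl]-5-methylhex-4-en-1-yn-3-one | CC(C)=CC(=O)C#Cc1cc2c(O[Si](C)(C)C(C)(C)C)cc(O[Si](C)(C)C(C)(C)C)cc2o1
A6 | alternative 3 | 2-[7-(tert-butyldimethylsilyloxy)-2,2-dimethyl-6-(3-methylbut-2-enyl)chroman-5-yl]-4,6-bis(tert-butyldimethylsilyloxy)benzofuran | CC(C)(C)[Si](C)(C)Oc1cc(O[Si](C)(C)C(C)(C)C)c2cc(-c3c(CC=C(C)C)c(O[Si](C)(C)C(C)(C)C)cc4c3CCC(C)(C)O4)oc2c1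
A7 | alternative 3 | 1-[7-(tert-butyldimethylsilyloxy)-2,2-dimethyl-6-(3-methylbut-2-enyl)chroman-5-yl]ethanone O-[3,5-bis(tert-butyldimethylsilyloxy)phenyl]oxime | CC(=NOc1cc(O[Si](C)(C)C(C)(C)C)cc(O[Si](C)(C)C(C)(C)C)c1)c1c(CC=C(C)C)c(O[Si](C)(C)C(C)(C)C)cc2OC(C)(C)CCc12
A8 | alternative 3 | 1-[7-(tert-butyldimethylsilyloxy)-2,2-dimethyl-6-(3-methylbut-2-enyl)chroman-5-yl]ethanone | CC(=O)c1c(CC=C(C)C)c(O[Si](C)(C)C(C)(C)C)cc2OC(C)(C)CCc12
A9 | alternative 3 | O-[3,5-bis(tert-butyldimethylsilyloxy)phenyl]hydroxylamine | NOc1cc(O[Si](C)(C)C(C)(C)C)cc(O[Si](C)(C)C(C)(C)C)c1
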